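The amounts set the frame. In the zeta run, starting material read 0% at 4.00 h, and the target fell after that reading. So I followed one molecule of starting material through two forks: it becomes target with chance B, and the target survives to time t with chance S = exp(−kt).

| setting | zeta | alpha | flask |
|---|---|---|---|
| starting material | 0.25 M | 0.40 M | 0.18 M |
| gas phase | 13 mM (held) | 13 mM (held) | 13 mM (held) |
| remark | run made earlier | run made earlier |  |
| time |  |  | 30 h |

| run | time / h | target / % | starting material / % |
|---|---|---|---|
| zeta | 2.50 | 17.4 | 7.5 |
| zeta | 4.00 | 19.8 | 0 |
| zeta | 6.00 | 18.9 | 0.2 |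
| zeta | 10.0 | 14.1 | 0 |
| zeta | 20.0 | 8.5 | 0 |
| zeta | 30.0 | 4.3 | 0.3 |
| alpha | 5.00 | 15.6 | 0.2 |
| alpha | 10.0 | 10.9 | 0.4 |
| alpha | 15.0 | 9.0 | 0 |
| alpha | 20.0 | 5.6 | 0 |
| alpha | 25.0 | 3.7 | 0.4 |
| alpha | 30.0 | 3.3 | 0 |

(standard deviation of a reading: 0.5 percentage points)

- at the start none of the gas phase is in solution

- midnight: doubling the saturation concentration of gas phase, all else as stated
- autumn: doubling the transfer coefficient of the gas phase, all else as stated

* how much target there is at 30 h, in percent of the starting material charged
* the change that raises the amount of target at 30 h, in percent of the starting material charged most ("none" if none brings more than 2 percentage points) (midnight / autumn / none)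
* amount of target at 30 h, in percent of the starting material charged, after autumn

The zeta run fell from 14.1% at 10.0 h to 4.3% at 30.0 h, so k = 0.0594 h⁻¹. This k is the tail constant, the pseudo-first-order loss of target per hour after starting material has reacted. The alpha run gave 0.0597 h⁻¹, about the same at a higher charge.

Running the tails back, B read 25.5% in the zeta run and 19.7% in the alpha run. B therefore fell with charge, as charge to the power −0.548. For the flask at 0.18 M, I took B = 30.6%. With S = 16.8% at 30 h, I reckoned 5.15%.

With S held as reckoned, a gain of 2 percentage points at 30 h needed 12 points more in B. I doubted autumn could add that, and midnight might speed the tail if gas takes part, so I chose none.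

The forecast gave 5.2%, none and 6.5%: "I choose none, though this is marginal".

The flask gave 4.55%, and the best change was none: autumn reached 5.80%, a gain of 1.3 points, less than 2 points, while midnight moved the amount by −3.5 points.

    gas phase ⇌ dissolved gas, rate k1*(csat - [dissolved gas]) (kL = 1.80 h⁻¹)
    starting material + dissolved gas → target (k = 150 L mol⁻¹ h⁻¹)
    starting material → side product (k = 0.750 h⁻¹)
    dissolved gas + target → over-reaction product (k = 5.30 L mol⁻¹ h⁻¹)

Carried on with k from 4.55%, the neighbour flask left until 3.0 d reckoned to 0.375%, and it held 0.258%.

Readings and results stem from a simulated flask for an exercise, noise included.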